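**Plan**

1. Retrosynthesis: the two benzyl ethers and an auxiliary bromine on ring A are removed. The trans-diol goes back through an epoxide to the chromene olefin. Ring C is opened at O1–C2 to a 2′-hydroxychalcone. C4–C4a and O1–C8a are then cut together, leaving an aryne (from a silyl triflate) and a chromenyl acrylic acid.
2. The acid goes back at its Cα=Cβ bond to a chromene aldehyde and malonic acid, and the dimethylpyran ring to the 1,1-dimethylpropargyl ether of 3-(benzyloxy)-4-hydroxybenzaldehyde.
3. Forward: the dimethylpyran ring is built first and the acrylic chain is added. Ring A is then joined through the aryne with no ring closure, ring C closes by oxa-Michael addition, and the olefin is oxidised before the benzyl groups and bromine are taken off.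
4. Enabling feature: in ring A the ketone carbon C4 sits on C4a and the ring oxygen O1 on the neighbouring C8a. This ortho acyl/oxy pair is what is left on the two carbons of an aryne triple bond when the C–O bond of a carboxylic acid adds across it.
5. Stereochemistry: C2 (S) comes from a chiral bifunctional thiourea in the oxa-Michael closure. Chroman C3 (R) and C4 (S) come from an (R,R)-salen manganese epoxidation followed by opening with water, with inversion at C4.

Key step: step 7

Assumption: the quinidine-derived thiourea is taken to give the 2S flavanone; if a pilot run shows the opposite sense, the quinine-derived pseudoenantiomer is used in the same step.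

**Route**

Step 1
Reactants: 1 4-(benzyloxy)phenol
Product: 2 4-(benzyloxy)-2,6-dibromophenol
Conditions: NBS (2.05 equiv), i-Pr2NH (10 mol %), CH2Cl2, 0 °C to rt
Reagents that add atoms: N-bromosuccinimide, O=C1CCC(=O)N1Br
Why: Amine-catalysed electrophilic aromatic bromination is directed to the two positions ortho to the free hydroxyl, the stronger activator, and should leave the positions next to the benzyl ether untouched.

Step 2
Reactants: 2 4-(benzyloxy)-2,6-dibromophenol
Product: 3 [4-(benzyloxy)-2,6-dibromophenoxy]trimethylsilane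
Conditions: HMDS, THF, reflux; evaporate
Reagents that add atoms: hexamethyldisilazane, C[Si](C)(C)N[Si](C)(C)C
Why: O-Silylation of the acidic phenol with HMDS gives the silyl ether needed for the oxygen-to-carbon silyl shift of the next step, with ammonia as the only by-product.

Step 3
Reactants: 3 [4-(benzyloxy)-2,6-dibromophenoxy]trimethylsilane
Product: 6 4-(benzyloxy)-2-bromo-6-(trimethylsilyl)phenyl trifluoromethanesulfonate, via aryllithium 4 (not isolated), via lithium phenolate 5 (not isolated)
Conditions: n-BuLi (1.05 equiv), THF, −78 °C; then Tf2O, −78 °C to rt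
Reagents that add atoms: trifluoromethanesulfonic anhydride, FC(F)(F)S(=O)(=O)OS(=O)(=O)C(F)(F)F
Why: Bromine–lithium exchange at one of the two equivalent bromines gives 4, the retro-Brook 1,3 O-to-C silyl shift gives 5, and O-triflation completes the standard preparation of an ortho-silyl aryl triflate from an ortho-bromophenol.

Step 4
Reactants: 7 3-(benzyloxy)-4-hydroxybenzaldehyde; 8 3-chloro-3-methylbut-1-yne
Product: 9 3-(benzyloxy)-4-[(2-methylbut-3-yn-2-yl)oxy]benzaldehyde
Conditions: K2CO3, KI, CuI (cat.), acetone, reflux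
Reagents that add atoms: none
Why: Copper-assisted Williamson-type O-propargylation of the para-formyl phenolate by the tertiary propargylic chloride is the usual entry to aryl 1,1-dimethylpropargyl ethers.

Step 5
Reactants: 9 3-(benzyloxy)-4-[(2-methylbut-3-yn-2-yl)oxy]benzaldehyde
Product: 12 8-(benzyloxy)-2,2-dimethyl-2H-chromene-6-carbaldehyde, via allenylphenol 10 (not isolated), via ortho-quinone methide 11 (not isolated)
Conditions: N,N-diethylaniline, 190 °C
Reagents that add atoms: none
Why: Aromatic propargyl Claisen rearrangement to the only free ortho carbon and enolisation give 10, whose 1,5-hydrogen shift to 11 and oxa-6π electrocyclisation close the dimethylpyran ring.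

Step 6
Reactants: 12 8-(benzyloxy)-2,2-dimethyl-2H-chromene-6-carbaldehyde; 13 malonic acid
Product: 15 (E)-3-[8-(benzyloxy)-2,2-dimethyl-2H-chromen-6-yl]prop-2-enoic acid, via arylidenemalonic acid 14 (not isolated)
Conditions: pyridine, piperidine (cat.), 90 °C
Reagents that add atoms: none
Why: Knoevenagel–Doebner condensation gives diacid 14, which loses CO2 in hot pyridine to the thermodynamically favoured E-acrylic acid.

Step 7
Reactants: 6 4-(benzyloxy)-2-bromo-6-(trimethylsilyl)phenyl trifluoromethanesulfonate; 15 (E)-3-[8-(benzyloxy)-2,2-dimethyl-2H-chromen-6-yl]prop-2-enoic acid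
Product: 20 (E)-1-[4-(benzyloxy)-2-bromo-6-hydroxyphenyl]-3-[8-(benzyloxy)-2,2-dimethyl-2H-chromen-6-yl]prop-2-en-1-one, via caesium carboxylate 16 (not isolated), via aryne 17 (not isolated), via aryl anion 18 (not isolated), via caesium phenolate 19 (not isolated)
Conditions: 6 (1.5 equiv), CsF (4 equiv), THF, 125 °C, sealed tube; aqueous work-up at 0 °C
Reagents that add atoms: none
Why: Fluoride removes the trimethylsilyl group of 6 and expels triflate to give aryne 17 while CsF converts 15 into carboxylate 16; the carboxylate oxygen adds to the aryne carbon remote from bromine to give aryl anion 18 on the carbon flanked by bromine, and this anion attacks the neighbouring ester carbonyl in a four-centre acyl shift that breaks the former acid C–O bond and leaves phenolate 19, protonated to 20 by the proton set aside on fluoride. The closest known reaction type is the fluoride-induced insertion of arynes into the C–O bond of carboxylic acids to give ortho-hydroxyaryl ketones, acrylic and cinnamic acids included. Two skeletal bonds form, C4–C4a and O1–C8a, no ring closes and no stereocentre is created, and the E double bond of the acid is carried through unchanged. The step needs regioselective oxygen addition, which the inductively withdrawing bromine beside the triple bond should secure by stabilising negative charge on its own neighbour, the more distant benzyloxy group having only a weak opposing effect. It also needs acyl transfer to outrun protonation of 18 and loss of bromide, which the intramolecular four-centre geometry, the ether solvent and the high temperature favour. Conjugate closure of 19 should be held back because the para-oxygen of the chromene lowers the electrophilicity of the enone β-carbon and the mixture is worked up cold.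

Step 8
Reactants: 20 (E)-1-[4-(benzyloxy)-2-bromo-6-hydroxyphenyl]-3-[8-(benzyloxy)-2,2-dimethyl-2H-chromen-6-yl]prop-2-en-1-one
Product: 21 (2S)-7-(benzyloxy)-2-[8-(benzyloxy)-2,2-dimethyl-2H-chromen-6-yl]-5-bromo-2,3-dihydro-4H-chromen-4-one
Conditions: quinidine-derived 9-epi-amino N-[3,5-bis(trifluoromethyl)phenyl]thiourea (10 mol %), toluene, −20 °C
Reagents that add atoms: none
Why: In this asymmetric intramolecular oxa-Michael addition (6-endo-trig) the quinuclidine nitrogen deprotonates the 2′-hydroxyl and the thiourea hydrogen-bonds the enone carbonyl, so the phenolate should add to one face of the E-enone and set C2 as S under catalyst control.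

Step 9
Reactants: 21 (2S)-7-(benzyloxy)-2-[8-(benzyloxy)-2,2-dimethyl-2H-chromen-6-yl]-5-bromo-2,3-dihydro-4H-chromen-4-one
Product: 22 (2S)-7-(benzyloxy)-2-[(3R,4R)-8-(benzyloxy)-3,4-epoxy-2,2-dimethyl-3,4-dihydro-2H-chromen-6-yl]-5-bromo-2,3-dihydro-4H-chromen-4-one
Conditions: (R,R)-[N,N′-bis(3,5-di-tert-butylsalicylidene)cyclohexane-1,2-diaminato]manganese chloride (5 mol %), mCPBA (2 equiv), NMO (5 equiv), CH2Cl2, −78 °C
Reagents that add atoms: 3-chloroperoxybenzoic acid, OOC(=O)c1cccc(Cl)c1
Why: Jacobsen epoxidation of the cis, aryl-conjugated 2,2-dimethylchromene olefin, the best substrate class for salen manganese catalysts, should deliver oxygen to one face under catalyst control and give the (3R,4R)-epoxide with the (R,R)-ligand, independently of the remote C2 centre.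

Step 10
Reactants: 22 (2S)-7-(benzyloxy)-2-[(3R,4R)-8-(benzyloxy)-3,4-epoxy-2,2-dimethyl-3,4-dihydro-2H-chromen-6-yl]-5-bromo-2,3-dihydro-4H-chromen-4-one
Product: 23 (2S)-7-(benzyloxy)-2-[(3R,4S)-8-(benzyloxy)-3,4-dihydroxy-2,2-dimethyl-3,4-dihydro-2H-chromen-6-yl]-5-bromo-2,3-dihydro-4H-chromen-4-one
Conditions: 1 M aq. H2SO4, acetone, 0 °C to rt
Reagents that add atoms: water, O
Why: Acid-catalysed epoxide hydrolysis should open the ring at the benzylic C4 by attack of water anti to the leaving oxygen, turning 4R into 4S while C3 keeps its configuration, which gives the trans-(3R,4S)-diol.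

Step 11
Reactants: 23 (2S)-7-(benzyloxy)-2-[(3R,4S)-8-(benzyloxy)-3,4-dihydroxy-2,2-dimethyl-3,4-dihydro-2H-chromen-6-yl]-5-bromo-2,3-dihydro-4H-chromen-4-one
Product: 24 (2S)-7-hydroxy-2-[(3R,4S)-3,4,8-trihydroxy-2,2-dimethyl-3,4-dihydro-2H-chromen-6-yl]-2,3-dihydro-4H-chromen-4-one
Conditions: H2 (1 atm), 10% Pd/C, NaOAc (1.5 equiv), EtOAc–MeOH, rt
Reagents that add atoms: none
Why: Palladium-catalysed hydrogenolysis should cleave both O-benzyl groups and the aryl C–Br bond in one operation, with NaOAc taking up the HBr so that the benzylic C4–OH and C2–O1 bonds and the three stereocentres are not exposed to acid.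

**Compound list**

1 | 4-(benzyloxy)phenol | Oc1ccc(OCc2ccccc2)cc1 | starting material
2 | 4-(benzyloxy)-2,6-dibromophenol | Oc1c(Br)cc(OCc2ccccc2)cc1Br | intermediate
3 | [4-(benzyloxy)-2,6-dibromophenoxy]trimethylsilane | C[Si](C)(C)Oc1c(Br)cc(OCc2ccccc2)cc1Br | intermediate
4 | [4-(benzyloxy)-2-bromo-6-lithiophenoxy]trimethylsilane | C[Si](C)(C)Oc1c(Br)cc(OCc2ccccc2)cc1[Li] | intermediate (not isolated)
5 | lithium 4-(benzyloxy)-2-bromo-6-(trimethylsilyl)phenolate | [Li+].[O-]c1c(Br)cc(OCc2ccccc2)cc1[Si](C)(C)C | intermediate (not isolated)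
6 | 4-(benzyloxy)-2-bromo-6-(trimethylsilyl)phenyl trifluoromethanesulfonate | C[Si](C)(C)c1cc(OCc2ccccc2)cc(Br)c1OS(=O)(=O)C(F)(F)F | intermediate
7 | 3-(benzyloxy)-4-hydroxybenzaldehyde | O=Cc1ccc(O)c(OCc2ccccc2)c1 | starting material
8 | 3-chloro-3-methylbut-1-yne | CC(C)(Cl)C#C | starting material
9 | 3-(benzyloxy)-4-[(2-methylbut-3-yn-2-yl)oxy]benzaldehyde | O=Cc1ccc(OC(C)(C)C#C)c(OCc2ccccc2)c1 | intermediate
10 | 3-(benzyloxy)-4-hydroxy-5-(3-methylbuta-1,2-dien-1-yl)benzaldehyde | O=Cc1cc(C=C=C(C)C)c(O)c(OCc2ccccc2)c1 | intermediate (not isolated)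
11 | 5-(benzyloxy)-3-(3-methylbut-2-en-1-ylidene)-4-oxocyclohexa-1,5-diene-1-carbaldehyde | CC(C)=CC=C1C=C(C=O)C=C(OCc2ccccc2)C1=O | intermediate (not isolated)
12 | 8-(benzyloxy)-2,2-dimethyl-2H-chromene-6-carbaldehyde | CC1(C)C=Cc2cc(C=O)cc(OCc3ccccc3)c2O1 | intermediate
13 | malonic acid | OC(=O)CC(O)=O | starting material
14 | 2-{[8-(benzyloxy)-2,2-dimethyl-2H-chromen-6-yl]methylidene}propanedioic acid | CC1(C)C=Cc2cc(C=C(C(O)=O)C(O)=O)cc(OCc3ccccc3)c2O1 | intermediate (not isolated)
15 | (E)-3-[8-(benzyloxy)-2,2-dimethyl-2H-chromen-6-yl]prop-2-enoic acid | CC1(C)C=Cc2cc(/C=C/C(O)=O)cc(OCc3ccccc3)c2O1 | intermediate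
16 | caesium (E)-3-[8-(benzyloxy)-2,2-dimethyl-2H-chromen-6-yl]prop-2-enoate | [Cs+].CC1(C)C=Cc2cc(/C=C/C([O-])=O)cc(OCc3ccccc3)c2O1 | intermediate (not isolated)
17 | 5-(benzyloxy)-3-bromobenzyne (5-(benzyloxy)-3-bromo-1,2-didehydrobenzene) | BrC1=CC(OCc2ccccc2)=CC#C1 | intermediate (not isolated)
18 | caesium 4-(benzyloxy)-2-bromo-6-{[(E)-3-(8-(benzyloxy)-2,2-dimethyl-2H-chromen-6-yl)prop-2-enoyl]oxy}benzen-1-ide | [Cs+].CC1(C)C=Cc2cc(/C=C/C(=O)Oc3cc(OCc4ccccc4)cc(Br)[c-]3)cc(OCc3ccccc3)c2O1 | intermediate (not isolated)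
19 | caesium 5-(benzyloxy)-3-bromo-2-[(E)-3-(8-(benzyloxy)-2,2-dimethyl-2H-chromen-6-yl)prop-2-enoyl]phenolate | [Cs+].CC1(C)C=Cc2cc(/C=C/C(=O)c3c([O-])cc(OCc4ccccc4)cc3Br)cc(OCc3ccccc3)c2O1 | intermediate (not isolated)
20 | (E)-1-[4-(benzyloxy)-2-bromo-6-hydroxyphenyl]-3-[8-(benzyloxy)-2,2-dimethyl-2H-chromen-6-yl]prop-2-en-1-one | CC1(C)C=Cc2cc(/C=C/C(=O)c3c(O)cc(OCc4ccccc4)cc3Br)cc(OCc3ccccc3)c2O1 | intermediate
21 | (2S)-7-(benzyloxy)-2-[8-(benzyloxy)-2,2-dimethyl-2H-chromen-6-yl]-5-bromo-2,3-dihydro-4H-chromen-4-one | CC1(C)C=Cc2cc([C@@H]3CC(=O)c4c(Br)cc(OCc5ccccc5)cc4O3)cc(OCc3ccccc3)c2O1 | intermediate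
22 | (2S)-7-(benzyloxy)-2-[(3R,4R)-8-(benzyloxy)-3,4-epoxy-2,2-dimethyl-3,4-dihydro-2H-chromen-6-yl]-5-bromo-2,3-dihydro-4H-chromen-4-one | CC1(C)Oc2c(OCc3ccccc3)cc([C@@H]3CC(=O)c4c(Br)cc(OCc5ccccc5)cc4O3)cc2[C@H]2O[C@H]21 | intermediate
23 | (2S)-7-(benzyloxy)-2-[(3R,4S)-8-(benzyloxy)-3,4-dihydroxy-2,2-dimethyl-3,4-dihydro-2H-chromen-6-yl]-5-bromo-2,3-dihydro-4H-chromen-4-one | CC1(C)Oc2c(OCc3ccccc3)cc([C@@H]3CC(=O)c4c(Br)cc(OCc5ccccc5)cc4O3)cc2[C@H](O)[C@H]1O | intermediate
24 | (2S)-7-hydroxy-2-[(3R,4S)-3,4,8-trihydroxy-2,2-dimethyl-3,4-dihydro-2H-chromen-6-yl]-2,3-dihydro-4H-chromen-4-one (CNP0281318.3) | CC1(C)Oc2c(O)cc([C@@H]3CC(=O)c4ccc(O)cc4O3)cc2[C@H](O)[C@H]1O | target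

**Step count**

Total: 11 steps. Longest linear sequence: 8 steps (7 → 9 → 12 → 15 → 20 → 21 → 22 → 23 → 24; the branch 1 → 2 → 3 → 6 joins at step 7 and is equally long).

**Steps most likely to fail**

Step 7. The aryl anion may be protonated before the acyl shift, which stops the reaction at the aryl ester. The aryne may also be consumed by the electron-rich chromene or by the product phenolate, and the phenolate may close onto the enone in the hot basic medium and give racemic flavanone. The fallback sets out from triflate 6 and aldehyde 12 and comes back at chalcone 20. Triflate 6 is heated with acetic acid and CsF in THF at 125 °C, the simplest case of the same insertion, to give 1-[4-(benzyloxy)-2-bromo-6-hydroxyphenyl]ethan-1-one F1. Claisen–Schmidt condensation of F1 with 12 (KOH, EtOH, rt, cold acidification) then gives 20. The enone is thus made by aldol chemistry after the aryne step and never meets hot fluoride.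

Step 8. Facial selectivity may be poor on this unactivated enone, an uncatalysed racemic closure may compete, and reversible ring opening under the basic catalyst may erode the enantiomeric purity. The fallback sets out from chalcone 20 and comes back at flavanone 21. Closure with NaOAc in refluxing EtOH gives racemic 7-(benzyloxy)-2-[8-(benzyloxy)-2,2-dimethyl-2H-chromen-6-yl]-5-bromo-2,3-dihydro-4H-chromen-4-one F2. Kinetic resolution by Noyori-type asymmetric transfer hydrogenation follows, with Cp*RhCl[(R,R)-TsDPEN] (TsDPEN = N-tosyl-1,2-diphenylethane-1,2-diamine monoanion) and HCO2H–Et3N in EtOAc, stopped near half conversion. It should reduce the 2R enantiomer to (2R,4R)-7-(benzyloxy)-2-[8-(benzyloxy)-2,2-dimethyl-2H-chromen-6-yl]-5-bromo-3,4-dihydro-2H-chromen-4-ol F3 and leave the 2S ketone 21, which is separated by chromatography.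

Step 11. The benzylic C4–OH of the chroman or the benzylic C2–O1 bond may be hydrogenolysed if HBr is not fully buffered. If the buffer is too basic, retro-Michael opening to the chalcone and saturation of its double bond may occur, and debromination may be incomplete. The fallback sets out from diol 23 and comes back at target 24. Radical debromination (Bu3SnH, AIBN, toluene, 80 °C) gives (2S)-7-(benzyloxy)-2-[(3R,4S)-8-(benzyloxy)-3,4-dihydroxy-2,2-dimethyl-3,4-dihydro-2H-chromen-6-yl]-2,3-dihydro-4H-chromen-4-one F4. Its benzyl ethers are then removed with H2 and Pd/C in EtOAc without additive, a hydrogenolysis that releases no acid, to give 24.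

**Further compounds**

F1 | step 7 | 1-[4-(benzyloxy)-2-bromo-6-hydroxyphenyl]ethan-1-one | CC(=O)c1c(O)cc(OCc2ccccc2)cc1Br
F2 | step 8 | racemic 7-(benzyloxy)-2-[8-(benzyloxy)-2,2-dimethyl-2H-chromen-6-yl]-5-bromo-2,3-dihydro-4H-chromen-4-one | CC1(C)C=Cc2cc(C3CC(=O)c4c(Br)cc(OCc5ccccc5)cc4O3)cc(OCc3ccccc3)c2O1
F3 | step 8 | (2R,4R)-7-(benzyloxy)-2-[8-(benzyloxy)-2,2-dimethyl-2H-chromen-6-yl]-5-bromo-3,4-dihydro-2H-chromen-4-ol | CC1(C)C=Cc2cc([C@H]3C[C@@H](O)c4c(Br)cc(OCc5ccccc5)cc4O3)cc(OCc3ccccc3)c2O1
F4 | step 11 | (2S)-7-(benzyloxy)-2-[(3R,4S)-8-(benzyloxy)-3,4-dihydroxy-2,2-dimethyl-3,4-dihydro-2H-chromen-6-yl]-2,3-dihydro-4H-chromen-4-one | CC1(C)Oc2c(OCc3ccccc3)cc([C@@H]3CC(=O)c4ccc(OCc5ccccc5)cc4O3)cc2[C@H](O)[C@H]1O
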